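## Structural features

The target is an isoflavone: a 4H-chromen-4-one in which benzene ring A (C4a, C5 to C8, C8a) is fused to pyranone ring C (O1, C2, C3, C4), and C3 carries ring B, a 3,4-dimethoxyphenyl group, through one C–C bond. Ring A is pentasubstituted: from C8a it bears O1, a 3-methylbut-2-enyl (prenyl) chain at C8, a free hydroxyl at C7, a methoxyl at C6 and its only hydrogen at C5, before C4a joins the C4 carbonyl. There is no stereocentre and no alkene geometry to control (the prenyl double bond ends in two methyl groups), so no stereocentres stand next to each other and the problem is one of regiochemistry and functional-group tolerance. The fragile parts are the prenyl group (under acid it adds the neighbouring C7 hydroxyl to give a chroman, or is hydrated), the free phenol, and C2 of ring C, a vinylogous ester carbon that hydroxide or amines can attack with ring opening. The real difficulty is C8: the prenyl chain sits between two oxygen-bearing carbons (C8a and C7), and the oxygens on C6 and C7 must end up differentiated as methyl ether and free phenol. The plan uses the fact that C4a is ortho to the O1-bearing C8a and para to the C7 oxygen, which makes it the most electron-rich free carbon of ring A. An acyl cation at C4, tethered through O1–C2=C3, can therefore close ring C onto it, and the same C7 oxygen carries the allyl group that later moves to C8.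

## Logic of the disconnections

**17 ⇒ 15 + 16.** The C2''=C3'' double bond of the side chain is cut (metathesis retron). The prenyl group would not survive an acidic ring closure, so its two terminal carbons are added last from a cheap alkene. The side chain simplifies to allyl. The forward step needs a ruthenium alkylidene to turn over next to a free ortho phenol without moving the double bond.

**15 ⇒ 13 (through 14).** The C8–C1'' bond is cut and the allyl group is reconnected to O7. A [3,3] shift can deliver carbon only ortho to O7, and C6 is occupied by methoxyl, so C8 is the only productive outcome. The same shift uncovers the C7 hydroxyl. The crowded C-substituent becomes a plain ether, and the C6/C7 oxygens are differentiated from the first step. The demand is that 13 tolerates about 200 °C.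

**13 ⇒ 11 (through 12).** The C4–C4a bond is cut, opening ring C. This is the one ring-forming bond that the electronics of ring A favour directly (ortho to O1, para to O7). It removes a ring and leaves an acyclic acid in which the two aryl halves are joined only through O1–C2=C3. The forward step needs the carboxyl carbon cis to the aryloxy group at the moment of attack, attack at C4a and not C8, and an O7 substituent that survives an acid anhydride. Allyl meets the last demand; a tertiary allylic or silyl group would not.

**11 ⇒ 10.** The ester O–C(CH3)3 bond is cut (protecting group). The acid must be masked while bases are used. A tert-butyl ester is removed by the same acid family that closes the ring, so hydroxide never meets the aryloxyacrylate, whose C2 it could attack. The forward step must keep the tert-butyl cation from alkylating ring A.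

**10 ⇒ 5 + 9.** The O1–C2 bond of the aryl vinyl ether is cut. This divides the molecule into a ring A phenol and a ring B acrylate of similar size. C2 of 9 is the β-carbon of an acrylate bearing a sulfonate, an electrophile suited to a phenoxide. The forward step needs attack at carbon and not at sulfur; geometry is helpful but not essential.

**9 ⇒ 8 ⇒ 7 ⇒ 6.** The O–S bond, then the C2–C3 bond (a formyl carbon joined to the benzylic carbon), then the ester bond are cut. Each is a standard enolate or acyl operation, and they lead back to a commercial arylacetic acid that already holds ring B and C3. The tosylation should place the sulfonate cis to the ester.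

**5 ⇒ 3 (through 4) ⇒ 1 + 2.** The aryl C–OH bond is traced back to an aryl C–CHO bond (oxidative aryl migration), then the O–allyl bond is cut. The starting aldehyde already has the 3-hydroxy-4-methoxy pattern that becomes 7-O/6-OMe. The oxidation must spare the allyl double bond.

## Other disconnections considered

**Alternative 1:** The cut is at O1–C8a and C8–C1'' together. Fluoride acting on silyl triflate A1 (4-methoxy-3-(methoxymethoxy)-2-(trimethylsilyl)phenyl triflate) would set free the C8–C8a aryne in the presence of the tertiary allylic alkoxide A2 (potassium 2-methylbut-3-en-2-olate). The alkoxide oxygen should add to C8a, remote from the C7 acetal oxygen, so that the aryl anion develops at C8 next to that inductively stabilising oxygen. The anion would then attack the vinyl terminus through a six-atom array as the O–CMe2 bond breaks, giving phenol A3 (4-methoxy-3-(methoxymethoxy)-2-(3-methylbut-2-enyl)phenol).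
- In its favour: O1 and the linear prenyl group arrive in one operation at low temperature, with no 200 °C rearrangement and no ruthenium. Ring A then has C8 occupied, so a later ring closure at C4a has no regiochemical alternative. On that point it is better than the chosen plan, which relies on the preference of C4a over C8.
- Against it here: the key step closes no ring. From A3 ring C must still be built (acylation at C4a, insertion of C2, acetal removal) with an acid-sensitive prenyl group flanked by two oxygens, which is the combination the chosen plan avoids by adding prenyl last. A1 is a 1,2,3,4-tetrasubstituted arene that needs several steps of its own. Proton transfer to the aryl anion could compete with the C–C bond formation and stop at the aryl ether.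
- Comparison: the mechanism is anionic and less established than a Friedel–Crafts closure matched to ring A electronics. Convergence is about equal. The step count is estimated at equal or higher (about five steps to A1, the key step, three or four afterwards).

**Alternative 2:** Ring A is not taken from an aromatic starting material but built, the last bond being C4a–C8a. Cyclobutenone A4 (the 4-alkenyl-4-methoxy-3-isopropoxy-2-prenylcyclobutenone whose alkenyl arm carries the dioxolane-masked C4 and the 3,4-dimethoxybenzyl group) would be heated in toluene. Four-electron ring opening, with the methoxyl turning outward and the alkenyl arm inward, gives a dienylketene. Six-electron closure joins the ketene carbon (C8a) to the alkene terminus (C4a), and tautomerisation gives phenol A5.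
- In its favour: every position of ring A is fixed by the order of additions to a squarate ester, so no aromatic substitution regiochemistry arises. In certainty of substitution pattern it is better than the chosen plan. The prenyl group is in place from the start, the key step is a reagent-free isomerisation at about 110 °C, and it is at least the equal of the chosen key step in atom economy.
- Against it here: A4 needs a long linear preparation (prenyl addition and rearrangement on the squarate, a separately made alkenyl-metal fragment, O-methylation of a hindered tertiary alkoxide). After A5 there remain ketal hydrolysis, insertion of C2 with ring closure, and cleavage of the C7 isopropyl ether with a boron trihalide right beside the prenyl group, where cyclisation to a chroman threatens.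
- Comparison: the method is more general structurally and mechanistically elegant, but the step count is clearly higher (twelve or more). Commercial aromatics already have the right oxygen pattern, so building ring A from scratch gains little here.

**Alternative 3:** The cut is at C3–C4. Keto aldehyde A6 (a salicylaldehyde ether carrying the O1–CH2–C(=O)–aryl chain, with prenyl, methoxymethyl ether and methoxyl already on ring A) would be treated with a triazolium-derived carbene and an amine base. The aldehyde carbon (C4) becomes an acyl anion equivalent and adds to the ketone carbon (C3) in a six-membered exo closure, giving racemic 3-hydroxychroman-4-one A7. Dehydration across C2–C3 and acetal removal would follow.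
- In its favour: the closure is catalytic, near neutral and at room temperature, and intramolecular aldehyde–ketone benzoin reactions to 3-hydroxychromanones are well established. The prenyl group can be carried through, so no later Claisen rearrangement or metathesis is needed. In mildness of the ring-forming step it is better than the chosen plan, and A6 is assembled by a simple phenacylation.
- Against it here: the fully substituted 3-prenylsalicylaldehyde behind A6 moves the hard problem (carbon at C8 between two oxygens, plus a formyl group at C4a) to earlier steps. The key step makes a stereocentre that is then destroyed and stops one oxidation level short of the chromone. Dehydrating a tertiary benzylic alcohol next to a carbonyl needs activation or acid, which puts the prenyl group and the acetal at risk.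
- Comparison: both plans close ring C by a bond to C4 and are equal in convergence. The chosen plan reaches the chromone oxidation level directly, from cheaper starting materials. The estimated step count is equal or slightly higher for this alternative (about ten to eleven).

Key step: step 8

Remark on the chemistry: compounds 8 to 12 are drawn Z (oxygen on C2 cis to the carboxyl carbon). Any E isomer formed in step 6 is carried along, because the acidic conditions of steps 7 and 8 interconvert the two geometries and only the Z form can close.

## Route

Step 1
Reactants: 1 isovanillin (3-hydroxy-4-methoxybenzaldehyde); 2 allyl bromide (3-bromoprop-1-ene)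
Product: 3 3-(allyloxy)-4-methoxybenzaldehyde
Conditions: K2CO3, DMF, 50 °C
Reagents that add atoms: allyl bromide (compound 2), C=CCBr
Why: Williamson ether synthesis; the phenoxide of 1, its only acidic site, displaces bromide from the unhindered allylic halide by SN2, and the aldehyde is inert to carbonate.

Step 2
Reactants: 3 3-(allyloxy)-4-methoxybenzaldehyde
Product: 5 3-(allyloxy)-4-methoxyphenol, via aryl formate 4 (not isolated)
Conditions: mCPBA, CH2Cl2, 0 °C to rt; then K2CO3 (cat.), MeOH, rt
Reagents that add atoms: mCPBA (3-chloroperoxybenzoic acid), OOC(=O)c1cccc(Cl)c1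
Why: Baeyer–Villiger oxidation, the peracid variant of the Dakin oxidation, used because 3 has no free hydroxyl ortho or para to the formyl group; the aryl group para to methoxyl migrates in preference to hydrogen and formate 4 is methanolysed once excess peracid has been washed out. The monosubstituted allyl alkene is epoxidised much more slowly than the electron-rich aldehyde is oxidised, so a small excess of peracid at low temperature should spare it.

Step 3
Reactants: 6 (3,4-dimethoxyphenyl)acetic acid
Product: 7 tert-butyl (3,4-dimethoxyphenyl)acetate
Conditions: Cl3CC(=NH)OtBu, CH2Cl2/cyclohexane, rt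
Reagents that add atoms: tert-butyl 2,2,2-trichloroacetimidate, CC(C)(C)OC(=N)C(Cl)(Cl)Cl
Why: Imidate esterification; the carboxylic acid protonates the imidate and its carboxylate captures the tert-butyl cation as neutral trichloroacetamide leaves, with no added strong acid that could alkylate the dimethoxyphenyl ring.

Step 4
Reactants: 7 tert-butyl (3,4-dimethoxyphenyl)acetate
Product: 8 tert-butyl (Z)-2-(3,4-dimethoxyphenyl)-3-hydroxyprop-2-enoate (hydrogen-bonded enol form of the α-formyl ester)
Conditions: NaH, HCO2Et, THF, 0 °C to rt; cold dilute HCl work-up
Reagents that add atoms: ethyl formate, CCOC=O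
Why: Crossed Claisen condensation (formylation); ethyl formate cannot enolise, the benzylic ester enolate attacks it, and deprotonation of the product drives the equilibrium. The hindered tert-butyl ester resists exchange with ethoxide.

Step 5
Reactants: 8 tert-butyl (Z)-2-(3,4-dimethoxyphenyl)-3-hydroxyprop-2-enoate
Product: 9 tert-butyl (Z)-2-(3,4-dimethoxyphenyl)-3-(tosyloxy)prop-2-enoate
Conditions: TsCl, TMEDA, LiCl, MeCN, 0 °C
Reagents that add atoms: 4-methylbenzenesulfonyl chloride, Cc1ccc(cc1)S(Cl)(=O)=O
Why: O-Sulfonylation of a chelated enolate (stereoselective enol tosylation); Li+ bridges the enolate oxygen and the ester carbonyl, so the tosyloxy group should end cis to the ester (Z), and the diamine activates TsCl and takes up HCl.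

Step 6
Reactants: 5 3-(allyloxy)-4-methoxyphenol; 9 tert-butyl (Z)-2-(3,4-dimethoxyphenyl)-3-(tosyloxy)prop-2-enoate
Product: 10 tert-butyl (Z)-3-[3-(allyloxy)-4-methoxyphenoxy]-2-(3,4-dimethoxyphenyl)prop-2-enoate
Conditions: Cs2CO3, MeCN, rt
Reagents that add atoms: none
Why: Nucleophilic vinylic substitution by addition–elimination; the phenoxide adds to the unsubstituted β-carbon of the acrylate, the ester enolate stabilised by the α-aryl group expels tosylate, and retention of geometry is expected if elimination is faster than bond rotation.

Step 7
Reactants: 10 tert-butyl (Z)-3-[3-(allyloxy)-4-methoxyphenoxy]-2-(3,4-dimethoxyphenyl)prop-2-enoate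
Product: 11 (Z)-3-[3-(allyloxy)-4-methoxyphenoxy]-2-(3,4-dimethoxyphenyl)prop-2-enoic acid
Conditions: CF3CO2H/CH2Cl2 (1:4), 0 °C to rt; evaporation from toluene
Reagents that add atoms: none
Why: Acidolysis of a tert-butyl ester (alkyl–oxygen cleavage with loss of 2-methylpropene); the aryl allyl ether, the methyl ethers and the enol ether, which the carboxyl group deactivates toward protonation, should survive anhydrous acid, and no hydroxide meets C2.

Step 8
Reactants: 11 (Z)-3-[3-(allyloxy)-4-methoxyphenoxy]-2-(3,4-dimethoxyphenyl)prop-2-enoic acid
Product: 13 7-(allyloxy)-3-(3,4-dimethoxyphenyl)-6-methoxy-4H-chromen-4-one, via mixed trifluoroacetic anhydride 12 (not isolated)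
Conditions: (CF3CO)2O (3 equiv), CH2Cl2, 0 °C to rt (CF3CO2H co-solvent, 40 °C, if closure lags)
Reagents that add atoms: none
Why: Intramolecular Friedel–Crafts acylation, for which the acid-mediated closure of 3-aryloxyacrylic acids to chromones is the closest known reaction type. The anhydride converts the carboxyl group into 12, whose trifluoroacetate leaves to give an acyl cation that the lone pair on O1 stabilises through the C2=C3 bond (acylium and ketene–oxocarbenium forms). In this cation the C2–C3 bond has partial single-bond character, so E and Z forms interconvert and material drains through the Z form, the only one in which C4 can reach ring A. C4 then bonds to C4a and ring C closes in a six-membered mode, endo with respect to the C4a–C8a arene bond and with the carbonyl oxygen outside the ring; the arenium ion is stabilised by the C7 allyloxy oxygen para to the point of attack, and loss of the C4a proton restores aromaticity. No stereocentre is formed. The selectivity needed is C4a over C8: C4a is para to the C7 oxygen and has one substituted neighbour, whereas C8 is ortho to both oxygens and flanked on both sides, so electronic and steric effects point the same way. Ring B cannot intercept the cation, since bonding to its ortho carbon would make a four-membered ring, and the tethered reaction should outrun intermolecular acylation. The allyl ether, the methyl ethers and the vinylogous ester of the product are stable to the anhydride at these temperatures.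

Step 9
Reactants: 13 7-(allyloxy)-3-(3,4-dimethoxyphenyl)-6-methoxy-4H-chromen-4-one
Product: 15 8-allyl-3-(3,4-dimethoxyphenyl)-7-hydroxy-6-methoxy-4H-chromen-4-one, via C8-allyl cyclohexadienone 14 (not isolated)
Conditions: PhNEt2, 200 °C, sealed tube, Ar
Reagents that add atoms: none
Why: Aromatic Claisen rearrangement ([3,3]-sigmatropic shift); migration to C6 gives a dienone that cannot enolise because C6 carries methoxyl and so reverts, whereas migration to C8 gives 14, which tautomerises irreversibly to phenol 15. The transient stereocentre of 14 is lost on enolisation.

Step 10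
Reactants: 15 8-allyl-3-(3,4-dimethoxyphenyl)-7-hydroxy-6-methoxy-4H-chromen-4-one; 16 2-methylbut-2-ene
Product: 17 3-(3,4-dimethoxyphenyl)-7-hydroxy-6-methoxy-8-(3-methylbut-2-enyl)-4H-chromen-4-one (target)
Conditions: second-generation Grubbs catalyst RuCl2(=CHPh)(H2IMes)(PCy3) (5 mol %), 2-methylbut-2-ene/CH2Cl2, 40 °C, sealed tube
Reagents that add atoms: 2-methylbut-2-ene (compound 16), CC=C(C)C
Why: Olefin cross-metathesis; the terminal allyl alkene exchanges its CH2 terminus for the isopropylidene end of the trisubstituted alkene used in large excess, propene escapes, and secondary metathesis should convert any but-2-enyl intermediate into the prenyl product. The electron-poor C2=C3 bond of ring C is inert, and the gem-dimethyl terminus leaves no geometry to control.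

## Compound list

1 | isovanillin (3-hydroxy-4-methoxybenzaldehyde) | COc1ccc(C=O)cc1O | starting material
2 | allyl bromide (3-bromoprop-1-ene) | C=CCBr | starting material
3 | 3-(allyloxy)-4-methoxybenzaldehyde | C=CCOc1cc(C=O)ccc1OC | intermediate
4 | 3-(allyloxy)-4-methoxyphenyl formate | C=CCOc1cc(OC=O)ccc1OC | intermediate (not isolated)
5 | 3-(allyloxy)-4-methoxyphenol | C=CCOc1cc(O)ccc1OC | intermediate
6 | (3,4-dimethoxyphenyl)acetic acid | COc1ccc(CC(=O)O)cc1OC | starting material
7 | tert-butyl (3,4-dimethoxyphenyl)acetate | COc1ccc(CC(=O)OC(C)(C)C)cc1OC | intermediate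
8 | tert-butyl (Z)-2-(3,4-dimethoxyphenyl)-3-hydroxyprop-2-enoate (enol of the α-formyl ester) | O/C=C(\C(=O)OC(C)(C)C)c1ccc(OC)c(OC)c1 | intermediate
9 | tert-butyl (Z)-2-(3,4-dimethoxyphenyl)-3-(tosyloxy)prop-2-enoate | Cc1ccc(cc1)S(=O)(=O)O/C=C(\C(=O)OC(C)(C)C)c1ccc(OC)c(OC)c1 | intermediate
10 | tert-butyl (Z)-3-[3-(allyloxy)-4-methoxyphenoxy]-2-(3,4-dimethoxyphenyl)prop-2-enoate | C=CCOc1cc(O/C=C(\C(=O)OC(C)(C)C)c2ccc(OC)c(OC)c2)ccc1OC | intermediate
11 | (Z)-3-[3-(allyloxy)-4-methoxyphenoxy]-2-(3,4-dimethoxyphenyl)prop-2-enoic acid | C=CCOc1cc(O/C=C(\C(=O)O)c2ccc(OC)c(OC)c2)ccc1OC | intermediate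
12 | (Z)-3-[3-(allyloxy)-4-methoxyphenoxy]-2-(3,4-dimethoxyphenyl)prop-2-enoic trifluoroacetic anhydride | C=CCOc1cc(O/C=C(\C(=O)OC(=O)C(F)(F)F)c2ccc(OC)c(OC)c2)ccc1OC | intermediate (not isolated)
13 | 7-(allyloxy)-3-(3,4-dimethoxyphenyl)-6-methoxy-4H-chromen-4-one | C=CCOc1cc2occ(-c3ccc(OC)c(OC)c3)c(=O)c2cc1OC | intermediate
14 | (±)-8-allyl-3-(3,4-dimethoxyphenyl)-6-methoxy-8H-chromene-4,7-dione | C=CCC1C(=O)C(OC)=CC2=C1OC=C(c3ccc(OC)c(OC)c3)C2=O | intermediate (not isolated)
15 | 8-allyl-3-(3,4-dimethoxyphenyl)-7-hydroxy-6-methoxy-4H-chromen-4-one | C=CCc1c(O)c(OC)cc2c(=O)c(-c3ccc(OC)c(OC)c3)coc12 | intermediate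
16 | 2-methylbut-2-ene | CC=C(C)C | starting material
17 | 3-(3,4-dimethoxyphenyl)-7-hydroxy-6-methoxy-8-(3-methylbut-2-enyl)-4H-chromen-4-one | COc1ccc(-c2coc3c(CC=C(C)C)c(O)c(OC)cc3c2=O)cc1OC | target

## Step count and least certain steps

Total: 10 steps. Longest linear sequence: 8 steps (6 to 17, steps 3 to 10). The ring A branch (1 to 5, steps 1 and 2) joins at step 6.

**Step 8 (key step).**
- What may go wrong: the oxygen-stabilised acyl cation is a weak electrophile, so the reaction may stall at the mixed anhydride. Equilibration to the reactive geometry may be slow. Intermolecular trifluoroacetylation of ring A, or acid-induced loss of the aryloxy group from C2, could then take over.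
- Fallback: it sets out from 6 and returns at 13, closing ring C at O1–C2 instead. Acid 6 and purchased 4-methoxybenzene-1,3-diol F1 are heated in BF3·OEt2, which acylates the carbon ortho to one hydroxyl and para to the other and gives 1-(2,4-dihydroxy-5-methoxyphenyl)-2-(3,4-dimethoxyphenyl)ethanone F2. DMF with MeSO2Cl and BF3·OEt2 then inserts C2 and cyclises to 7-hydroxy-3-(3,4-dimethoxyphenyl)-6-methoxy-4H-chromen-4-one F3. Its only phenol is allylated with 2 (K2CO3, DMF) to give 13.

**Step 6.**
- What may go wrong: sulfonyl transfer, in which the phenoxide attacks sulfur instead of C3 and regenerates the enolate of 8. Scrambling of the alkene geometry is tolerable.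
- Fallback: it sets out from 8 and returns at 10. Vilsmeier-type chlorination ((COCl)2, DMF cat., CH2Cl2, 0 °C) gives tert-butyl (Z)-3-chloro-2-(3,4-dimethoxyphenyl)prop-2-enoate F4, whose only electrophilic site is carbon. Phenol 5 with Cs2CO3 in DMF then substitutes chloride to give 10.

**Step 7.**
- What may go wrong: Friedel–Crafts tert-butylation of the electron-rich ring A by the departing cation, and protonation at C3 followed by hydrolytic loss of the aryloxy group if moisture is present.
- Fallback: it sets out from 6 and returns at 11, replacing the acid-labile ester by a fluoride-labile one.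
  - Acid 6 is esterified with 2-(trimethylsilyl)ethanol (DCC, DMAP) to 2-(trimethylsilyl)ethyl (3,4-dimethoxyphenyl)acetate F5.
  - Formylation as in step 4 gives 2-(trimethylsilyl)ethyl (Z)-2-(3,4-dimethoxyphenyl)-3-hydroxyprop-2-enoate F6.
  - Tosylation as in step 5 gives 2-(trimethylsilyl)ethyl (Z)-2-(3,4-dimethoxyphenyl)-3-(tosyloxy)prop-2-enoate F7.
  - Substitution with 5 as in step 6 gives 2-(trimethylsilyl)ethyl (Z)-3-[3-(allyloxy)-4-methoxyphenoxy]-2-(3,4-dimethoxyphenyl)prop-2-enoate F8.
  - Bu4NF in THF fragments the ester to 11 without acid or hydroxide.

**Step 9.**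
- What may go wrong: thermal degradation at 200 °C, loss of the allyl group, or addition of the new phenol to the allyl double bond to give a dihydrofuran.
- Fallback: it sets out from 13 and returns at 17, bypassing step 10 as well, by using an ether that rearranges at much lower temperature.
  - Pd(PPh3)4 (zerovalent palladium) with morpholine removes the allyl group to give 7-hydroxy-3-(3,4-dimethoxyphenyl)-6-methoxy-4H-chromen-4-one F3, the compound already described under step 8.
  - Alkylation with 3-chloro-3-methylbut-1-yne (DBU, CuCl2 cat., MeCN) gives 3-(3,4-dimethoxyphenyl)-6-methoxy-7-[(2-methylbut-3-yn-2-yl)oxy]-4H-chromen-4-one F9.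
  - Semi-hydrogenation (H2, Pd on CaCO3 poisoned with Pb(OAc)2, quinoline) gives 3-(3,4-dimethoxyphenyl)-6-methoxy-7-[(2-methylbut-3-en-2-yl)oxy]-4H-chromen-4-one F10.
  - A Claisen shift of F10 (Eu(fod)3 cat., CHCl3, 60 °C) places the prenyl group on C8 and gives 17.

**Step 10.**
- What may go wrong: migration of the allyl double bond into conjugation with ring A by catalyst-derived Ru–H species, slow turnover through coordination of the ortho phenol to ruthenium, and incomplete exchange that stops at the but-2-enyl stage.
- Fallback: it sets out from 15 and returns at 17, masking the phenol during the metathesis.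
  - Ac2O and pyridine give 8-allyl-3-(3,4-dimethoxyphenyl)-6-methoxy-4-oxo-4H-chromen-7-yl acetate F11.
  - Cross-metathesis with 16 under the conditions of step 10 gives 3-(3,4-dimethoxyphenyl)-6-methoxy-8-(3-methylbut-2-enyl)-4-oxo-4H-chromen-7-yl acetate F12.
  - K2CO3 (cat.) in MeOH removes the acetate to give 17.

## Further compounds

F1 | step 8 | 4-methoxybenzene-1,3-diol (purchased) | COc1ccc(O)cc1O
F2 | step 8 | 1-(2,4-dihydroxy-5-methoxyphenyl)-2-(3,4-dimethoxyphenyl)ethanone | COc1ccc(CC(=O)c2cc(OC)c(O)cc2O)cc1OC
F3 | step 8 | 7-hydroxy-3-(3,4-dimethoxyphenyl)-6-methoxy-4H-chromen-4-one | COc1ccc(-c2coc3cc(O)c(OC)cc3c2=O)cc1OC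
F4 | step 6 | tert-butyl (Z)-3-chloro-2-(3,4-dimethoxyphenyl)prop-2-enoate | Cl/C=C(\C(=O)OC(C)(C)C)c1ccc(OC)c(OC)c1
F5 | step 7 | 2-(trimethylsilyl)ethyl (3,4-dimethoxyphenyl)acetate | COc1ccc(CC(=O)OCC[Si](C)(C)C)cc1OC
F6 | step 7 | 2-(trimethylsilyl)ethyl (Z)-2-(3,4-dimethoxyphenyl)-3-hydroxyprop-2-enoate | O/C=C(\C(=O)OCC[Si](C)(C)C)c1ccc(OC)c(OC)c1
F7 | step 7 | 2-(trimethylsilyl)ethyl (Z)-2-(3,4-dimethoxyphenyl)-3-(tosyloxy)prop-2-enoate | Cc1ccc(cc1)S(=O)(=O)O/C=C(\C(=O)OCC[Si](C)(C)C)c1ccc(OC)c(OC)c1
F8 | step 7 | 2-(trimethylsilyl)ethyl (Z)-3-[3-(allyloxy)-4-methoxyphenoxy]-2-(3,4-dimethoxyphenyl)prop-2-enoate | C=CCOc1cc(O/C=C(\C(=O)OCC[Si](C)(C)C)c2ccc(OC)c(OC)c2)ccc1OC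
F9 | step 9 | 3-(3,4-dimethoxyphenyl)-6-methoxy-7-[(2-methylbut-3-yn-2-yl)oxy]-4H-chromen-4-one | C#CC(C)(C)Oc1cc2occ(-c3ccc(OC)c(OC)c3)c(=O)c2cc1OC
F10 | step 9 | 3-(3,4-dimethoxyphenyl)-6-methoxy-7-[(2-methylbut-3-en-2-yl)oxy]-4H-chromen-4-one | C=CC(C)(C)Oc1cc2occ(-c3ccc(OC)c(OC)c3)c(=O)c2cc1OC
F11 | step 10 | 8-allyl-3-(3,4-dimethoxyphenyl)-6-methoxy-4-oxo-4H-chromen-7-yl acetate | C=CCc1c(OC(C)=O)c(OC)cc2c(=O)c(-c3ccc(OC)c(OC)c3)coc12
F12 | step 10 | 3-(3,4-dimethoxyphenyl)-6-methoxy-8-(3-methylbut-2-enyl)-4-oxo-4H-chromen-7-yl acetate | CC(C)=CCc1c(OC(C)=O)c(OC)cc2c(=O)c(-c3ccc(OC)c(OC)c3)coc12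
A1 | alternative 1 | 4-methoxy-3-(methoxymethoxy)-2-(trimethylsilyl)phenyl trifluoromethanesulfonate | COCOc1c(OC)ccc(OS(=O)(=O)C(F)(F)F)c1[Si](C)(C)C
A2 | alternative 1 | potassium 2-methylbut-3-en-2-olate | [K+].[O-]C(C)(C)C=C
A3 | alternative 1 | 4-methoxy-3-(methoxymethoxy)-2-(3-methylbut-2-enyl)phenol | COCOc1c(OC)ccc(O)c1CC=C(C)C
A4 | alternative 2 | (±)-4-{(E)-2-[2-(3,4-dimethoxybenzyl)-1,3-dioxolan-2-yl]ethenyl}-4-methoxy-2-(3-methylbut-2-enyl)-3-(propan-2-yloxy)cyclobut-2-en-1-one | O=C1C(CC=C(C)C)=C(OC(C)C)C1(OC)/C=C/C2(Cc3ccc(OC)c(OC)c3)OCCO2
A5 | alternative 2 | 2-[2-(3,4-dimethoxybenzyl)-1,3-dioxolan-2-yl]-4-methoxy-6-(3-methylbut-2-enyl)-5-(propan-2-yloxy)phenol | CC(C)Oc1c(OC)cc(C3(Cc2ccc(OC)c(OC)c2)OCCO3)c(O)c1CC=C(C)C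
A6 | alternative 3 | 2-[2-(3,4-dimethoxyphenyl)-2-oxoethoxy]-5-methoxy-4-(methoxymethoxy)-3-(3-methylbut-2-enyl)benzaldehyde | COCOc1c(OC)cc(C=O)c(OCC(=O)c2ccc(OC)c(OC)c2)c1CC=C(C)C
A7 | alternative 3 | (±)-3-(3,4-dimethoxyphenyl)-3-hydroxy-6-methoxy-7-(methoxymethoxy)-8-(3-methylbut-2-enyl)chroman-4-one | COCOc1c(OC)cc2c(c1CC=C(C)C)OCC(O)(c3ccc(OC)c(OC)c3)C2=O
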